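**Plan**

1. Retrosynthesis: open the seven-membered lactone at its aryl ester C(=O)–O bond; cut the diaryl ether at the O–C bond to ring A; in the dihydropyranone ring fused to ring B, cut C3–C2 and O1–C8a together, which excises acetone (chroman-4-one numbering).
2. Enabling feature: ring carbon C8a, which carries O1, is ortho to C4a, which carries the C4 ketone. An ortho-fluoro acetophenone therefore holds both the nucleophilic methyl carbon (future C3) and a ketone-activated C–F carbon (future C8a); acetone supplies C2 with its two methyl groups and O1.
3. Forward, ring B: 4-fluoro-2-methylphenol is elaborated to the fully substituted acetophenone (steps 1–6), acetone is annulated to close the dihydropyranone ring (step 7), and the C6 oxygen is freed (step 8).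
4. Forward, ring A and union: 2,6-difluoro-4-methylbenzaldehyde gives the ring A fluoride (steps 9–11). Its formyl and ester groups, both kept in the target, activate the fluorine for diaryl ether formation (step 12). Debenzylation (step 13) and lactonisation (step 14) close the seven-membered ring last.
5. Helper groups: a MOM group on the C6 oxygen (on in step 2, off in step 8) and three benzyl groups (off in step 13); fluorine is the leaving group in both rings.
6. Stereochemistry: the target has no stereocentre (C2 carries two methyl groups), so none has to be set.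

Key step: step 7

Remark: 2,6-difluoro-4-methylbenzaldehyde and 4-fluoro-2-methylphenol are taken to be catalogue chemicals.

**Route**

Step 1
Reactants: 1 4-fluoro-2-methylphenol
Product: 2 5-fluoro-2-hydroxy-3-methylbenzaldehyde
Conditions: MgCl2, Et3N, (CH2O)n, MeCN, reflux
Reagents that add atoms: paraformaldehyde (as formaldehyde), C=O
Why: Magnesium-phenoxide-directed ortho-formylation (Casnati–Skattebøl reaction) can reach only the one free ortho position, because the other ortho carbon carries the methyl group and the para carbon the fluorine.

Step 2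
Reactants: 2 5-fluoro-2-hydroxy-3-methylbenzaldehyde
Product: 3 5-fluoro-2-(methoxymethoxy)-3-methylbenzaldehyde
Conditions: MOMCl, iPr2NEt, CH2Cl2, 0 °C to rt
Reagents that add atoms: chloromethyl methyl ether, COCCl
Why: O-alkylation of the phenol with the alpha-chloro ether gives the MOM acetal, which should survive the peracid, organolithium and enolate steps and can later be removed by acid without loss of benzyl ethers.

Step 3
Reactants: 3 5-fluoro-2-(methoxymethoxy)-3-methylbenzaldehyde
Product: 5 5-fluoro-2-(methoxymethoxy)-3-methylphenol, via aryl formate 4 (not isolated)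
Conditions: mCPBA, CH2Cl2, rt; then K2CO3 (cat.), MeOH, rt
Reagents that add atoms: mCPBA, OOC(=O)c1cccc(Cl)c1
Why: Baeyer–Villiger oxidation in its Dakin sense, in which the ortho-alkoxyaryl group migrates to oxygen in preference to hydrogen, followed by base-catalysed methanolysis of the formate.

Step 4
Reactants: 5 5-fluoro-2-(methoxymethoxy)-3-methylphenol
Product: 6 1-(benzyloxy)-5-fluoro-2-(methoxymethoxy)-3-methylbenzene
Conditions: BnBr, K2CO3, DMF, rt
Reagents that add atoms: benzyl bromide, BrCc1ccccc1
Why: Williamson ether synthesis on the only free phenol, which places the benzyl group that stays until the final hydrogenolysis.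

Step 5
Reactants: 6 1-(benzyloxy)-5-fluoro-2-(methoxymethoxy)-3-methylbenzene
Product: 7 1-(benzyloxy)-4-bromo-5-fluoro-2-(methoxymethoxy)-3-methylbenzene
Conditions: NBS, MeCN, 0 °C to rt
Reagents that add atoms: N-bromosuccinimide, O=C1CCC(=O)N1Br
Why: Electrophilic aromatic bromination goes para to the benzyloxy group, at the carbon between methyl and fluorine, because the MOM-bearing oxygen has no free ortho or para position and the site ortho to the benzyloxy group is shielded by it.

Step 6
Reactants: 7 1-(benzyloxy)-4-bromo-5-fluoro-2-(methoxymethoxy)-3-methylbenzene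
Product: 9 1-[4-(benzyloxy)-6-fluoro-3-(methoxymethoxy)-2-methylphenyl]ethan-1-one, via aryllithium 8 (not isolated)
Conditions: n-BuLi, THF, −78 °C; MeC(O)N(OMe)Me, −78 °C; aq NH4Cl
Reagents that add atoms: N-methoxy-N-methylacetamide, CON(C)C(C)=O
Why: Bromine–lithium exchange followed by Weinreb ketone synthesis, in which the ortho-fluoro aryllithium is kept cold to prevent loss of LiF and the chelated tetrahedral adduct stops the acylation at the ketone.

Step 7
Reactants: 9 1-[4-(benzyloxy)-6-fluoro-3-(methoxymethoxy)-2-methylphenyl]ethan-1-one; 10 acetone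
Product: 13 7-(benzyloxy)-6-(methoxymethoxy)-2,2,5-trimethylchroman-4-one, via lithium enolate 11 (not isolated), via lithium aldolate 12 (not isolated)
Conditions: LiN(SiMe3)2, THF, −78 °C; acetone (5 equiv), −78 °C; then DMPU, −78 to 50 °C
Reagents that add atoms: none
Why: Proposed new method: LiN(SiMe3)2 turns the acetyl group of 9 into lithium enolate 11, whose carbon adds to the carbonyl carbon of acetone (aldol addition, CH2–CMe2 bond) to give tertiary alkoxide 12, and on warming this alkoxide attacks the fluorine-bearing ring carbon ortho to the ketone and expels fluoride by addition–elimination (O–aryl bond), which drains the reversible aldol equilibrium toward product. The closest known reaction types are the directed aldol addition of aryl methyl ketone lithium enolates to ketones and the intramolecular SNAr closure of ortho-fluoroaryl ketones that carry an oxygen nucleophile to chromones and xanthones; the whole is the polarity-reversed counterpart of the Kabbe chromanone synthesis, with the ring oxygen coming from acetone instead of a phenol. The dihydropyranone ring closes in a 6-endo-trig sense, the alkoxide adding to the beta carbon of the aryl-embedded beta-fluoro enone C4(=O)–C4a=C8a–F before fluoride leaves. No stereocentre arises because C2 carries two identical methyl groups, so no element of stereocontrol is needed. The step needs chemoselectivity for cross-aldol addition and ipso substitution over acetone self-condensation, retro-aldol loss and dehydration of the aldolate; this should be secured because only one fluorine sits ortho to the ketone, fluoride loss is the only irreversible exit from the equilibrating mixture, and the C6 oxygen is a MOM ether twisted out of the ring plane by its two neighbours, so it cannot feed electron density to the para C–F carbon as a free phenoxide would.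

Step 8
Reactants: 13 7-(benzyloxy)-6-(methoxymethoxy)-2,2,5-trimethylchroman-4-one
Product: 14 7-(benzyloxy)-6-hydroxy-2,2,5-trimethylchroman-4-one
Conditions: HCl (3 M), MeOH, 40 °C
Reagents that add atoms: none
Why: Acid-catalysed acetal exchange with methanol removes the MOM group, while the benzyl ether and the dihydropyranone ring are stable to dilute acid.

Step 9
Reactants: 15 2,6-difluoro-4-methylbenzaldehyde
Product: 16 2-(benzyloxy)-6-fluoro-4-methylbenzaldehyde
Conditions: BnOH, NaH, THF, 0 °C to rt
Reagents that add atoms: benzyl alcohol, OCc1ccccc1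
Why: SNAr of one aldehyde-activated ortho fluorine by sodium benzyl oxide, after which the new alkoxy group deactivates the ring so that the second fluorine is kept.

Step 10
Reactants: 16 2-(benzyloxy)-6-fluoro-4-methylbenzaldehyde
Product: 17 6-(benzyloxy)-3-bromo-2-fluoro-4-methylbenzaldehyde
Conditions: NBS, DMF, rt
Reagents that add atoms: N-bromosuccinimide, O=C1CCC(=O)N1Br
Why: Electrophilic aromatic bromination para to the benzyloxy group and meta to the aldehyde, at the carbon between fluorine and methyl, as is usual for 2-alkoxybenzaldehydes.

Step 11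
Reactants: 17 6-(benzyloxy)-3-bromo-2-fluoro-4-methylbenzaldehyde
Product: 18 benzyl 4-(benzyloxy)-2-fluoro-3-formyl-6-methylbenzoate
Conditions: Pd(OAc)2, Xantphos, CO (1 atm), BnOH, Et3N, toluene, 90 °C
Reagents that add atoms: carbon monoxide, [C-]#[O+]; benzyl alcohol, OCc1ccccc1
Why: Palladium-catalysed alkoxycarbonylation of the aryl bromide (oxidative addition, CO insertion, alcoholysis of the acylpalladium species) with the wide-bite-angle ligand Xantphos, while neutral benzyl alcohol with an amine base in toluene should leave the activated fluorine in place.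

Step 12
Reactants: 14 7-(benzyloxy)-6-hydroxy-2,2,5-trimethylchroman-4-one; 18 benzyl 4-(benzyloxy)-2-fluoro-3-formyl-6-methylbenzoate
Product: 19 benzyl 4-(benzyloxy)-2-{[7-(benzyloxy)-2,2,5-trimethyl-4-oxochroman-6-yl]oxy}-3-formyl-6-methylbenzoate
Conditions: Cs2CO3, DMSO, 60 °C
Reagents that add atoms: none
Why: SNAr in which the formyl and ester groups, both ortho to the C–F carbon of 18, stabilise the Meisenheimer intermediate and the small fluoride leaving group lets the cesium phenoxide of 14 form the fourfold ortho-substituted diaryl ether.

Step 13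
Reactants: 19 benzyl 4-(benzyloxy)-2-{[7-(benzyloxy)-2,2,5-trimethyl-4-oxochroman-6-yl]oxy}-3-formyl-6-methylbenzoate
Product: 20 3-formyl-4-hydroxy-2-[(7-hydroxy-2,2,5-trimethyl-4-oxochroman-6-yl)oxy]-6-methylbenzoic acid
Conditions: H2 (1 atm), Pd/C, EtOAc, rt
Reagents that add atoms: none
Why: Catalytic hydrogenolysis cleaves the two aryl benzyl ethers and the benzyl ester in one operation, and the aryl ketone and the aldehyde (hydrogen-bonded to the freed ortho hydroxyl) should survive at 1 atm in a non-protic solvent.

Step 14
Reactants: 20 3-formyl-4-hydroxy-2-[(7-hydroxy-2,2,5-trimethyl-4-oxochroman-6-yl)oxy]-6-methylbenzoic acid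
Product: 21 mollicellin A
Conditions: DCC, CH2Cl2 (high dilution), rt
Reagents that add atoms: none
Why: Carbodiimide activation of the acid and intramolecular attack by the C7 phenol of ring B closes the seven-membered lactone (the standard depsidone lactonisation), while the ring A phenol is hydrogen-bonded to the aldehyde and could react only intermolecularly, which dilution suppresses.

**Compound list**

1 | 4-fluoro-2-methylphenol | Cc1cc(F)ccc1O | starting material
2 | 5-fluoro-2-hydroxy-3-methylbenzaldehyde | Cc1cc(F)cc(C=O)c1O | intermediate
3 | 5-fluoro-2-(methoxymethoxy)-3-methylbenzaldehyde | COCOc1c(C)cc(F)cc1C=O | intermediate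
4 | 5-fluoro-2-(methoxymethoxy)-3-methylphenyl formate (formed in the flask) | COCOc1c(C)cc(F)cc1OC=O | intermediate
5 | 5-fluoro-2-(methoxymethoxy)-3-methylphenol | COCOc1c(C)cc(F)cc1O | intermediate
6 | 1-(benzyloxy)-5-fluoro-2-(methoxymethoxy)-3-methylbenzene | COCOc1c(C)cc(F)cc1OCc1ccccc1 | intermediate
7 | 1-(benzyloxy)-4-bromo-5-fluoro-2-(methoxymethoxy)-3-methylbenzene | COCOc1c(C)c(Br)c(F)cc1OCc1ccccc1 | intermediate
8 | [4-(benzyloxy)-6-fluoro-3-(methoxymethoxy)-2-methylphenyl]lithium (formed in the flask) | [Li]c1c(C)c(OCOC)c(OCc2ccccc2)cc1F | intermediate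
9 | 1-[4-(benzyloxy)-6-fluoro-3-(methoxymethoxy)-2-methylphenyl]ethan-1-one | CC(=O)c1c(C)c(OCOC)c(OCc2ccccc2)cc1F | intermediate
10 | acetone | CC(C)=O | starting material
11 | lithium 1-[4-(benzyloxy)-6-fluoro-3-(methoxymethoxy)-2-methylphenyl]ethen-1-olate (formed in the flask) | [Li]OC(=C)c1c(C)c(OCOC)c(OCc2ccccc2)cc1F | intermediate
12 | lithium 4-[4-(benzyloxy)-6-fluoro-3-(methoxymethoxy)-2-methylphenyl]-2-methyl-4-oxobutan-2-olate (formed in the flask) | [Li]OC(C)(C)CC(=O)c1c(C)c(OCOC)c(OCc2ccccc2)cc1F | intermediate
13 | 7-(benzyloxy)-6-(methoxymethoxy)-2,2,5-trimethylchroman-4-one | CC1(C)CC(=O)c2c(C)c(OCOC)c(OCc3ccccc3)cc2O1 | intermediate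
14 | 7-(benzyloxy)-6-hydroxy-2,2,5-trimethylchroman-4-one | CC1(C)CC(=O)c2c(C)c(O)c(OCc3ccccc3)cc2O1 | intermediate
15 | 2,6-difluoro-4-methylbenzaldehyde | Cc1cc(F)c(C=O)c(F)c1 | starting material
16 | 2-(benzyloxy)-6-fluoro-4-methylbenzaldehyde | Cc1cc(F)c(C=O)c(OCc2ccccc2)c1 | intermediate
17 | 6-(benzyloxy)-3-bromo-2-fluoro-4-methylbenzaldehyde | Cc1cc(OCc2ccccc2)c(C=O)c(F)c1Br | intermediate
18 | benzyl 4-(benzyloxy)-2-fluoro-3-formyl-6-methylbenzoate | Cc1cc(OCc2ccccc2)c(C=O)c(F)c1C(=O)OCc1ccccc1 | intermediate
19 | benzyl 4-(benzyloxy)-2-{[7-(benzyloxy)-2,2,5-trimethyl-4-oxochroman-6-yl]oxy}-3-formyl-6-methylbenzoate | Cc1cc(OCc2ccccc2)c(C=O)c(Oc2c(C)c3c(cc2OCc2ccccc2)OC(C)(C)CC3=O)c1C(=O)OCc1ccccc1 | intermediate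
20 | 3-formyl-4-hydroxy-2-[(7-hydroxy-2,2,5-trimethyl-4-oxochroman-6-yl)oxy]-6-methylbenzoic acid | Cc1cc(O)c(C=O)c(Oc2c(C)c3c(cc2O)OC(C)(C)CC3=O)c1C(=O)O | intermediate
21 | mollicellin A | Cc1cc(O)c(C=O)c2c1C(=O)Oc1cc3c(c(C)c1O2)C(=O)CC(C)(C)O3 | target

**Count and risks**

Total step count: 14. Longest linear sequence: 11 steps (steps 1–8, then 12–14).

Steps most likely to fail:

Step 7 (bears the label). Retro-aldol reversion of the tertiary aldolate, acetone self-condensation or dehydration of the aldolate may outrun the ring-closing displacement of fluoride on the electron-rich ring. The fallback sets out from 9 and comes back at 13. Claisen condensation of 9 with ethyl acetate (NaH, THF) would give 1-[4-(benzyloxy)-6-fluoro-3-(methoxymethoxy)-2-methylphenyl]butane-1,3-dione F1. Its enolate oxygen would displace the ortho fluorine on heating (K2CO3, DMF, 100 °C), a known chromone-forming SNAr with no retro-aldol-prone intermediate, to give 7-(benzyloxy)-6-(methoxymethoxy)-2,5-dimethyl-4H-chromen-4-one F2. Conjugate addition of Me2CuLi with Me3SiCl (THF, −78 °C) would then place the second methyl group at C2 and deliver 13.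

Step 12. Substitution at a C–F carbon flanked on both sides, by a phenoxide that is itself flanked on both sides, may be slow enough for acyl transfer from the benzyl ester to the phenoxide, or ester hydrolysis, to take over. The fallback sets out from 14 and 17 and comes back at 19. The ether would be formed one step earlier, on bromide 17, whose fluorine is activated by the ortho formyl group and has bromine instead of an ester as second neighbour (Cs2CO3, DMSO, 80 °C). This would give 6-(benzyloxy)-3-bromo-2-{[7-(benzyloxy)-2,2,5-trimethyl-4-oxochroman-6-yl]oxy}-4-methylbenzaldehyde F3. Palladium-catalysed benzyloxycarbonylation of F3 (Pd(OAc)2, Xantphos, CO, BnOH, Et3N, toluene) would then install the ester and give 19.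

Step 13. Once the benzyl groups are gone, hydrogenation may continue at the aldehyde carbonyl, to the benzylic alcohol and on to a methyl group. The fallback sets out from 19 and comes back at 20. The reductive cleavage would be replaced by a non-reductive one: BCl3 with pentamethylbenzene as benzyl cation scavenger (CH2Cl2, −78 °C) would remove both benzyl ethers and the benzyl ester with no hydrogen source present. No new compound arises on this path (F0).

Further compounds
F1 | step 7 | 1-[4-(benzyloxy)-6-fluoro-3-(methoxymethoxy)-2-methylphenyl]butane-1,3-dione | CC(=O)CC(=O)c1c(C)c(OCOC)c(OCc2ccccc2)cc1F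
F2 | step 7 | 7-(benzyloxy)-6-(methoxymethoxy)-2,5-dimethyl-4H-chromen-4-one | CC1=CC(=O)c2c(C)c(OCOC)c(OCc3ccccc3)cc2O1
F3 | step 12 | 6-(benzyloxy)-3-bromo-2-{[7-(benzyloxy)-2,2,5-trimethyl-4-oxochroman-6-yl]oxy}-4-methylbenzaldehyde | Cc1cc(OCc2ccccc2)c(C=O)c(Oc2c(C)c3c(cc2OCc2ccccc2)OC(C)(C)CC3=O)c1Br
F0 | step 13 | none | none
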